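**Plan**
Retrosynthetic cuts, in order: the exocyclic C5=CH bond (vinylogous Knoevenagel), the four C–Br bonds (phenol bromination), the C3–C(acyl) bond together with a temporary O–C4 bond (nitrile oxide (3+2) cycloaddition), and the C4–aryl bond (Suzuki–Miyaura).
Enabling feature: the aroyl C=O, C3 and C4 form an α,β-unsaturated ketone (O=C–C3=C4), the dehydrated aldol that a 2-isoxazoline ring O–N=C–C3–C4 masks. Lactone carbonyl C2 and the C4 aryl group polarise C3=C4 of the butenolide ring so that the nitrile oxide carbon goes to C3.
Forward: the butenolide ring is bought and arylated at C4. An aryl nitrile oxide then adds across C3=C4 to fuse a temporary isoxazoline ring onto the lactone. N–O cleavage, hydrolysis and dehydration return the C3=C4 alkene, now carrying the aroyl group. Demethylation, fourfold bromination and a final benzylidene condensation follow.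
Stereochemistry: the only stereo-element of the target is the Z exocyclic alkene, set under thermodynamic control in the last step. The two stereocentres of the cycloadduct are transient and are erased in step 4.

Key step: step 3

Assumption: compounds 7, 8 and 9 are racemic and one enantiomer is written; compounds 1, 2, 4 and 13 are taken as commercial.

**Step 1**
Reactants: 1 4-bromofuran-2(5H)-one; 2 (4-methoxyphenyl)boronic acid
Product: 3 4-(4-methoxyphenyl)furan-2(5H)-one
Conditions: PdCl2(PPh3)2 (3 mol%), KF (3 equiv), THF/H2O, 60 °C
Reagents that add atoms: none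
Why: Suzuki–Miyaura coupling, in which the C4–Br bond of the β-bromobutenolide (a vinylogous acyl bromide) should add readily to zerovalent palladium and fluoride activates the boronic acid without opening the lactone.

**Step 2**
Reactants: 4 (E)-4-methoxybenzaldehyde oxime
Product: 5 (Z)-N-hydroxy-4-methoxybenzimidoyl chloride
Conditions: NCS (1.05 equiv), DMF, rt
Reagents that add atoms: N-chlorosuccinimide (NCS), O=C1CCC(=O)N1Cl
Why: Chlorination of the aldoxime C–H by NCS (hydroximoyl chloride formation) is the standard entry to aryl nitrile oxides and should be faster than chlorination of the anisole ring.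

**Step 3**
Reactants: 3 4-(4-methoxyphenyl)furan-2(5H)-one; 5 (Z)-N-hydroxy-4-methoxybenzimidoyl chloride
Product: 7 cis-fused isoxazoline (3aS*,6aS*)-3,6a-bis(4-methoxyphenyl)-3a,6a-dihydrofuro[3,4-d]isoxazol-4(6H)-one (racemic), via 4-methoxybenzonitrile oxide 6 (not isolated)
Conditions: KHCO3 (solid, excess), EtOAc, 50 °C; 5 (3 equiv) added in portions over several hours
Reagents that add atoms: none
Why: KHCO3 dehydrochlorinates 5 to nitrile oxide 6 at a low stationary concentration, and 6 adds across the C3=C4 bond of butenolide 3 in a concerted but asynchronous Huisgen (3+2) cycloaddition that forms the C3–C(aryl)=N bond (the later C3–acyl bond) and a temporary O–C4 bond. The closest known reaction type is the nitrile oxide cycloaddition to 2(5H)-furanones, coumarins and cinnamic esters, which generally places the dipole carbon on the α-carbon and the dipole oxygen on the β-carbon. The isoxazoline ring closes by suprafacial (3+2) cycloaddition onto a planar alkene, so the new five-membered ring is necessarily cis-fused to the lactone. The two new stereocentres (C3a and C6a) are fixed relative to each other by that suprafacial addition, the adduct is racemic, and both centres are erased in step 4. The step needs regioselectivity and chemoselectivity over furoxan formation: the first is secured by three factors that point the same way (conjugation of C3=C4 to lactone carbonyl C2, the C4 aryl group that takes the dipole oxygen at the benzylic carbon, and the unsubstituted C3–H position that accepts the bulky aryl-bearing dipole carbon), the second by portionwise addition of excess 5 so that 6 stays dilute while 3 is concentrated.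

**Step 4**
Reactants: 7 cis-fused isoxazoline
Product: 10 enone 3-(4-methoxybenzoyl)-4-(4-methoxyphenyl)furan-2(5H)-one, via hydroxy imine 8 (not isolated), via hydroxy ketone 9 (not isolated)
Conditions: Mo(CO)6 (1 equiv), MeCN/H2O (10:1), 80 °C; then aq. HCl (2 M), THF, 40 °C
Reagents that add atoms: water, O
Why: Reductive N–O cleavage of a 2-isoxazoline by Mo(CO)6 (the isoxazoline route to aldols) should give hydroxy imine 8, aqueous acid hydrolyses it to hydroxy ketone 9, and the tertiary p-methoxybenzylic hydroxyl β to two carbonyl groups is lost by acid-promoted dehydration to restore the C3=C4 bond, which removes both stereocentres.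

**Step 5**
Reactants: 10 3-(4-methoxybenzoyl)-4-(4-methoxyphenyl)furan-2(5H)-one
Product: 11 3-(4-hydroxybenzoyl)-4-(4-hydroxyphenyl)furan-2(5H)-one
Conditions: BBr3 (5 equiv), CH2Cl2, −78 °C to rt; then H2O
Reagents that add atoms: none
Why: Lewis acid-mediated aryl methyl ether cleavage with BBr3 should free both phenols while the butenolide and the diaryl-type ketone survive at low temperature.

**Step 6**
Reactants: 11 3-(4-hydroxybenzoyl)-4-(4-hydroxyphenyl)furan-2(5H)-one
Product: 12 3-(3,5-dibromo-4-hydroxybenzoyl)-4-(3,5-dibromo-4-hydroxyphenyl)furan-2(5H)-one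
Conditions: Br2 (4.1 equiv), KBr, dioxane/H2O, rt
Reagents that add atoms: bromine, BrBr
Why: Electrophilic aromatic bromination, in which each free phenol directs to its two ortho positions (para is blocked) and the phenol rings should react much faster than the electron-poor butenolide alkene.

**Step 7**
Reactants: 12 3-(3,5-dibromo-4-hydroxybenzoyl)-4-(3,5-dibromo-4-hydroxyphenyl)furan-2(5H)-one; 13 4-hydroxybenzaldehyde
Product: 14 cadiolide A, (Z)-3-(3,5-dibromo-4-hydroxybenzoyl)-4-(3,5-dibromo-4-hydroxyphenyl)-5-(4-hydroxybenzylidene)furan-2(5H)-one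
Conditions: piperidine, MeOH, rt
Reagents that add atoms: none
Why: Vinylogous Knoevenagel condensation at the C5 methylene, which is acidified by the 3-aroylbutenolide (its anion is a 2-oxidofuran), and reversible addition–elimination should deliver the thermodynamically preferred Z alkene with the new aryl group syn to the ring oxygen and away from the C4 aryl group.

**Compound list**
1 | 4-bromofuran-2(5H)-one | O=C1OCC(Br)=C1 | starting material
2 | (4-methoxyphenyl)boronic acid | COc1ccc(cc1)B(O)O | starting material
3 | 4-(4-methoxyphenyl)furan-2(5H)-one | COc1ccc(cc1)C1=CC(=O)OC1 | intermediate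
4 | (E)-4-methoxybenzaldehyde oxime | O/N=C/c1ccc(OC)cc1 | starting material
5 | (Z)-N-hydroxy-4-methoxybenzimidoyl chloride | O/N=C(\Cl)c1ccc(OC)cc1 | intermediate
6 | 4-methoxybenzonitrile oxide | COc1ccc(cc1)C#[N+][O-] | intermediate
7 | (3aS*,6aS*)-3,6a-bis(4-methoxyphenyl)-3a,6a-dihydrofuro[3,4-d]isoxazol-4(6H)-one, cis-fused, racemic | O=C1OC[C@]2(c3ccc(OC)cc3)ON=C(c3ccc(OC)cc3)[C@H]12 | intermediate
8 | (3S*,4S*)-4-hydroxy-3-[imino(4-methoxyphenyl)methyl]-4-(4-methoxyphenyl)dihydrofuran-2(3H)-one, imidoyl group cis to hydroxyl, racemic | N=C(c1ccc(OC)cc1)[C@@H]1C(=O)OC[C@@]1(O)c1ccc(OC)cc1 | intermediate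
9 | (3R*,4S*)-4-hydroxy-3-(4-methoxybenzoyl)-4-(4-methoxyphenyl)dihydrofuran-2(3H)-one, aroyl group cis to hydroxyl, racemic, C3 epimerisable | O=C(c1ccc(OC)cc1)[C@@H]1C(=O)OC[C@@]1(O)c1ccc(OC)cc1 | intermediate
10 | 3-(4-methoxybenzoyl)-4-(4-methoxyphenyl)furan-2(5H)-one | COc1ccc(cc1)C(=O)C1=C(COC1=O)c1ccc(OC)cc1 | intermediate
11 | 3-(4-hydroxybenzoyl)-4-(4-hydroxyphenyl)furan-2(5H)-one | O=C(c1ccc(O)cc1)C1=C(COC1=O)c1ccc(O)cc1 | intermediate
12 | 3-(3,5-dibromo-4-hydroxybenzoyl)-4-(3,5-dibromo-4-hydroxyphenyl)furan-2(5H)-one | O=C(c1cc(Br)c(O)c(Br)c1)C1=C(COC1=O)c1cc(Br)c(O)c(Br)c1 | intermediate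
13 | 4-hydroxybenzaldehyde | O=Cc1ccc(O)cc1 | starting material
14 | cadiolide A | O=C1O/C(=C\c2ccc(O)cc2)C(c2cc(Br)c(O)c(Br)c2)=C1C(=O)c1cc(Br)c(O)c(Br)c1 | target

**Step count**
Total steps: 7. Longest linear sequence: 6 steps (steps 1, 3, 4, 5, 6 and 7).

**Steps most likely to fail**

Step 3. The cycloaddition to a trisubstituted, doubly conjugated alkene may be slower than dimerisation of the nitrile oxide to its furoxan, and the base may open the adduct prematurely. The fallback replaces the cycloaddition by cross-coupling at C3 and sets out from boronic acid 2. Regioselective Suzuki–Miyaura coupling of 2 with 3,4-dibromofuran-2(5H)-one at the more electrophilic C4–Br bond (PdCl2(PPh3)2, KF, THF/H2O) should give 3-bromo-4-(4-methoxyphenyl)furan-2(5H)-one F1. Stannylation with (Bu3Sn)2 and Pd(PPh3)4 in toluene at 100 °C should give 4-(4-methoxyphenyl)-3-(tributylstannyl)furan-2(5H)-one F2. Stille acylation of F2 with 4-methoxybenzoyl chloride (PdCl2(PPh3)2, toluene, 80 °C) should form the same C3–acyl bond and return to the route at enone 10.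

Step 4. Reductive cleavage may stall at the enamino lactone tautomer of 8, or the aldol may fragment by retro-aldol cleavage of the C3–C4 bond before it dehydrates. The fallback avoids reduction and sets out from isoxazoline 7. DBU in CH2Cl2 should remove the acidic C3a proton and expel the oxime oxygen from C6a (E1cB ring opening) to give (Z)-3-[(hydroxyimino)(4-methoxyphenyl)methyl]-4-(4-methoxyphenyl)furan-2(5H)-one F3, which already contains the C3=C4 bond. Transoximation with aqueous glyoxylic acid in AcOH should then release the ketone and return to the route at enone 10.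

Step 6. Bromination may also occur at the enolisable C5 methylene through the 2-hydroxyfuran tautomer, or stop short on the less activated 4-hydroxybenzoyl ring. The fallback blocks C5 before bromination and sets out from bisphenol 11. Knoevenagel condensation with 4-methoxybenzaldehyde (piperidine, MeOH) should give (Z)-3-(4-hydroxybenzoyl)-4-(4-hydroxyphenyl)-5-(4-methoxybenzylidene)furan-2(5H)-one F4, in which C5 carries no hydrogen and the third ring is a much less reactive anisole. Br2/KBr (4 equiv) should then brominate only the two phenol rings to give (Z)-3-(3,5-dibromo-4-hydroxybenzoyl)-4-(3,5-dibromo-4-hydroxyphenyl)-5-(4-methoxybenzylidene)furan-2(5H)-one F5. BBr3 demethylation of F5 returns to the route at target 14.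

**Further compounds**
F1 | step 3 | 3-bromo-4-(4-methoxyphenyl)furan-2(5H)-one | COc1ccc(cc1)C1=C(Br)C(=O)OC1
F2 | step 3 | 4-(4-methoxyphenyl)-3-(tributylstannyl)furan-2(5H)-one | CCCC[Sn](CCCC)(CCCC)C1=C(COC1=O)c1ccc(OC)cc1
F3 | step 4 | (Z)-3-[(hydroxyimino)(4-methoxyphenyl)methyl]-4-(4-methoxyphenyl)furan-2(5H)-one | O/N=C(\C1=C(c2ccc(OC)cc2)COC1=O)c1ccc(OC)cc1
F4 | step 6 | (Z)-3-(4-hydroxybenzoyl)-4-(4-hydroxyphenyl)-5-(4-methoxybenzylidene)furan-2(5H)-one | O=C1O/C(=C\c2ccc(OC)cc2)C(c2ccc(O)cc2)=C1C(=O)c1ccc(O)cc1
F5 | step 6 | (Z)-3-(3,5-dibromo-4-hydroxybenzoyl)-4-(3,5-dibromo-4-hydroxyphenyl)-5-(4-methoxybenzylidene)furan-2(5H)-one | O=C1O/C(=C\c2ccc(OC)cc2)C(c2cc(Br)c(O)c(Br)c2)=C1C(=O)c1cc(Br)c(O)c(Br)c1
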